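**Retrosynthetic overview**

1. Hansfordiol G (17) comes from β-resorcylate 14 by ester hydrolysis, decarboxylation and desilylation; the ring carboxyl of 14 is the unused chain end of a tetraketide.
2. Feature: ring carbon C5 of the resorcinol and side-chain carbons C1′–C17′ are the intact C18 skeleton of (9Z,16S)-16-hydroxyoleic acid, with C5 as its carboxyl carbon. The other five ring carbons and both phenolic oxygens are three acetate units less one CO2.
3. Key disconnection: both ring bonds at the chain-bearing carbon of 14 (one by C-acylation, one by aldol) lead back to silyl-protected hydroxyoleate ester 10 and methyl 3,5-dioxohexanoate 11 as its trianion. The benzene ring is the only ring and is formed in step 5.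
4. Ester 10 comes from a Z-selective Wittig union of C10–C18 phosphonium salt 7 with methyl 9-oxononanoate 8. Salt 7 comes from (S)-1,2-epoxybutane 2 and the Grignard reagent of 1-bromo-5-chloropentane 1; the stereocentre is bought and never touched.

Key step: step 5

Remark: methyl 9-oxononanoate (8) and methyl 3,5-dioxohexanoate (11) are treated as purchasable reagents.

**Route**

Step 1
Reactants: 1 1-bromo-5-chloropentane; 2 (S)-1,2-epoxybutane
Product: 4 (S)-9-chlorononan-3-ol, via 5-chloropentylmagnesium bromide 3 (not isolated)
Conditions: Mg, THF, 20–30 °C; then CuI (10 mol%), 2, THF, –30 → 0 °C; sat. aq. NH4Cl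
Reagents that add atoms: none
Why: Magnesium inserts into the C–Br bond in preference to C–Cl, and the copper(I)-catalysed Grignard opening of the monosubstituted epoxide is an SN2 attack at the unsubstituted CH2, so the purchased (S) carbinol carbon is carried over unchanged.

Step 2
Reactants: 4 (S)-9-chlorononan-3-ol
Product: 5 (S)-tert-butyl[(9-chlorononan-3-yl)oxy]dimethylsilane
Conditions: TBSCl, imidazole, DMF, rt
Reagents that add atoms: tert-butyldimethylsilyl chloride, CC(C)(C)[Si](C)(C)Cl
Why: Imidazole-promoted silylation of a secondary alcohol is a standard protection that leaves the primary chloride and the stereocentre untouched, since only the O–H bond reacts.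

Step 3
Reactants: 5 (S)-tert-butyl[(9-chlorononan-3-yl)oxy]dimethylsilane
Product: 7 [(7S)-7-(tert-butyldimethylsilyloxy)nonyl]triphenylphosphonium iodide, via alkyl iodide 6 (not isolated)
Conditions: NaI, PPh3, MeCN, reflux
Reagents that add atoms: sodium iodide, [Na+].[I-]; triphenylphosphine, c1ccc(cc1)P(c1ccccc1)c1ccccc1
Why: Finkelstein exchange, driven by precipitation of NaCl from acetonitrile, gives the primary iodide, which quaternises triphenylphosphine by SN2 under neutral conditions that a secondary silyl ether tolerates.

Step 4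
Reactants: 7 [(7S)-7-(tert-butyldimethylsilyloxy)nonyl]triphenylphosphonium iodide; 8 methyl 9-oxononanoate
Product: 10 methyl (9Z,16S)-16-(tert-butyldimethylsilyloxy)octadec-9-enoate, via phosphonium ylide 9 (not isolated)
Conditions: NaHMDS, THF, –78 → 0 °C; then 8, –78 °C → rt
Reagents that add atoms: none
Why: The Wittig reaction of a non-stabilised ylide with an aliphatic aldehyde under lithium-free conditions passes through the kinetically favoured cis-oxaphosphetane and should give the Z-alkene, while the aldehyde outcompetes the methyl ester at –78 °C and the remote stereocentre is not involved.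

Step 5
Reactants: 10 methyl (9Z,16S)-16-(tert-butyldimethylsilyloxy)octadec-9-enoate; 11 methyl 3,5-dioxohexanoate
Product: 14 methyl 2,4-dihydroxy-6-[(8Z,15S)-15-(tert-butyldimethylsilyloxy)heptadec-8-en-1-yl]benzoate, via trilithium trianion 12 (not isolated), via triketo ester 13 (not isolated)
Conditions: 11 (2.5 equiv), LDA (7.5 equiv), THF, –78 → 0 °C; then 10, 0 °C → rt; then H2O, 0 °C → rt (dilute aq. LiOH/THF); 1 M HCl to pH 3
Reagents that add atoms: none
Why: The terminal C6 carbanion of trianion 12, formed last and least stabilised, adds to the ester carbonyl of 10 and methoxide is expelled (Claisen-type C-acylation of a β-dicarbonyl polyanion), giving tetraketide 13 as its polyenolate; the surplus trianion absorbs the newly acidic C6–H, which is why 11 is used in excess. On dilution with water the medium becomes dilute aqueous hydroxide, in which the C7 carbonyl of 13 is still a ketone, and the C2 enolate carbon (between the ester and the C3 ketone) adds to C7 in a 6-(enolendo)-exo-trig aldol closure; loss of water from the carbinol and enolisation of the C3 and C5 carbonyls then give the benzene ring, whose chain-bearing carbon is the former carboxyl carbon of 10. The closest known reaction type is ester acylation of 1,3-dicarbonyl polyanions followed by aldol aromatisation of a 3,5,7-triketo ester to a 6-alkyl-β-resorcylate, the laboratory counterpart of the C2-to-C7 folding of alkylresorcinol synthases. No stereocentre is created, and the silyl ether and the Z-alkene lie far from every enolisable position and are inert to amide base and hydroxide. The step needs aldol closure to win over C6-to-C1 Claisen closure (acylphloroglucinol) and over O-cyclisation (pyrone); this is secured because in water the C7 ketone of 13 is a better electrophile than its methyl ester, because 10 offers only one electrophilic site, and because anhydrous alkoxide, magnesium salts and strong acid are kept away until the ring has closed.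

Step 6
Reactants: 14 methyl 2,4-dihydroxy-6-[(8Z,15S)-15-(tert-butyldimethylsilyloxy)heptadec-8-en-1-yl]benzoate
Product: 15 2,4-dihydroxy-6-[(8Z,15S)-15-(tert-butyldimethylsilyloxy)heptadec-8-en-1-yl]benzoic acid
Conditions: KOH (excess), EtOH/H2O, reflux, Ar; then 1 M HCl, 0 °C, pH 3
Reagents that add atoms: potassium hydroxide, [K+].[OH-] (its oxygen becomes the carboxyl OH)
Why: Forcing saponification (acyl–oxygen cleavage) of the di-ortho-substituted benzoate should give the acid, since a secondary alkyl silyl ether and an isolated alkene withstand hydroxide, and any acid that already loses CO2 here is simply the product of step 7.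

Step 7
Reactants: 15 2,4-dihydroxy-6-[(8Z,15S)-15-(tert-butyldimethylsilyloxy)heptadec-8-en-1-yl]benzoic acid
Product: 16 5-[(8Z,15S)-15-(tert-butyldimethylsilyloxy)heptadec-8-en-1-yl]benzene-1,3-diol
Conditions: DMF (degassed), 130 °C, Ar
Reagents that add atoms: none
Why: 2,4-Dihydroxybenzoic acids undergo thermal protodecarboxylation readily, because ipso protonation is assisted by the ortho and para hydroxyl groups, and neither the silyl ether nor the Z-alkene reacts at this temperature.

Step 8
Reactants: 16 5-[(8Z,15S)-15-(tert-butyldimethylsilyloxy)heptadec-8-en-1-yl]benzene-1,3-diol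
Product: 17 hansfordiol G, 5-[(8Z,15S)-15-hydroxyheptadec-8-en-1-yl]benzene-1,3-diol
Conditions: p-TsOH·H2O (10 mol%), MeOH, rt, Ar
Reagents that add atoms: none
Why: Acid-catalysed methanolysis cleaves the Si–O bond of the silyl ether and not the C–O bond, so the (S) configuration at C15′ is retained, and the resorcinol and the isolated Z-alkene are stable to catalytic acid at room temperature.

**Compound list**

1 | 1-bromo-5-chloropentane | ClCCCCCBr | starting material
2 | (S)-1,2-epoxybutane | CC[C@H]1CO1 | starting material
3 | 5-chloropentylmagnesium bromide | ClCCCCC[Mg]Br | intermediate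
4 | (S)-9-chlorononan-3-ol | CC[C@H](O)CCCCCCCl | intermediate
5 | (S)-tert-butyl[(9-chlorononan-3-yl)oxy]dimethylsilane | CC[C@H](O[Si](C)(C)C(C)(C)C)CCCCCCCl | intermediate
6 | (S)-tert-butyl[(9-iodononan-3-yl)oxy]dimethylsilane | CC[C@H](O[Si](C)(C)C(C)(C)C)CCCCCCI | intermediate
7 | [(7S)-7-(tert-butyldimethylsilyloxy)nonyl]triphenylphosphonium iodide | CC[C@H](O[Si](C)(C)C(C)(C)C)CCCCCC[P+](c1ccccc1)(c1ccccc1)c1ccccc1.[I-] | intermediate
8 | methyl 9-oxononanoate | COC(=O)CCCCCCCC=O | starting material
9 | [(7S)-7-(tert-butyldimethylsilyloxy)nonylidene]triphenylphosphorane | CC[C@H](O[Si](C)(C)C(C)(C)C)CCCCCC=P(c1ccccc1)(c1ccccc1)c1ccccc1 | intermediate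
10 | methyl (9Z,16S)-16-(tert-butyldimethylsilyloxy)octadec-9-enoate | CC[C@H](O[Si](C)(C)C(C)(C)C)CCCCC/C=C\CCCCCCCC(=O)OC | intermediate
11 | methyl 3,5-dioxohexanoate | CC(=O)CC(=O)CC(=O)OC | starting material
12 | trilithium trianion of methyl 3,5-dioxohexanoate (C2, C4, C6 deprotonated) | [Li+].[Li+].[Li+].[CH2-]C(=O)[CH-]C(=O)[CH-]C(=O)OC | intermediate
13 | methyl (15Z,22S)-22-(tert-butyldimethylsilyloxy)-3,5,7-trioxotetracos-15-enoate | CC[C@H](O[Si](C)(C)C(C)(C)C)CCCCC/C=C\CCCCCCCC(=O)CC(=O)CC(=O)CC(=O)OC | intermediate
14 | methyl 2,4-dihydroxy-6-[(8Z,15S)-15-(tert-butyldimethylsilyloxy)heptadec-8-en-1-yl]benzoate | CC[C@H](O[Si](C)(C)C(C)(C)C)CCCCC/C=C\CCCCCCCc1cc(O)cc(O)c1C(=O)OC | intermediate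
15 | 2,4-dihydroxy-6-[(8Z,15S)-15-(tert-butyldimethylsilyloxy)heptadec-8-en-1-yl]benzoic acid | CC[C@H](O[Si](C)(C)C(C)(C)C)CCCCC/C=C\CCCCCCCc1cc(O)cc(O)c1C(=O)O | intermediate
16 | 5-[(8Z,15S)-15-(tert-butyldimethylsilyloxy)heptadec-8-en-1-yl]benzene-1,3-diol | CC[C@H](O[Si](C)(C)C(C)(C)C)CCCCC/C=C\CCCCCCCc1cc(O)cc(O)c1 | intermediate
17 | hansfordiol G, 5-[(8Z,15S)-15-hydroxyheptadec-8-en-1-yl]benzene-1,3-diol | CC[C@H](O)CCCCC/C=C\CCCCCCCc1cc(O)cc(O)c1 | target

**Step count**

Total steps: 8. Longest linear sequence: 8 steps (1/2 → 17); 8 and 11 enter as purchased reagents.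

**Steps most likely to fail**

1. Step 5. The strongly basic trianion may remove an α-proton from the enolisable ester instead of adding to its carbonyl, which stalls the acylation or leads to self-condensation of the ester. The open tetraketide may also close the wrong way, by Claisen closure or O-cyclisation.
Fallback, from 10 back to 15: aminolysis of 10 with MeNH(OMe)·HCl and i-PrMgCl (THF, –20 °C) should give the Weinreb amide (9Z,16S)-16-(tert-butyldimethylsilyloxy)-N-methoxy-N-methyloctadec-9-enamide F1. The dilithium dianion of 2,2-dimethyl-6-(2-oxopropyl)-4H-1,3-dioxin-4-one (LDA, THF, –78 °C) is then C-acylated at its terminal carbon by F1 to give the diketo-dioxinone 6-[(12Z,19S)-19-(tert-butyldimethylsilyloxy)-2,4-dioxohenicos-12-en-1-yl]-2,2-dimethyl-4H-1,3-dioxin-4-one F2. With Et3N in CH2Cl2 at rt, F2 should undergo the same C2-to-C7 aldol and dehydration; because the carboxyl is locked in the dioxinone ring, Claisen closure cannot compete. The product is the acetonide-masked resorcylate 7-hydroxy-2,2-dimethyl-5-[(8Z,15S)-15-(tert-butyldimethylsilyloxy)heptadec-8-en-1-yl]-4H-1,3-benzodioxin-4-one F3. Aqueous KOH/THF opens the benzodioxinone and, after cold acidification, the route is rejoined at acid 15, which also bypasses step 6.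

2. Step 6. Hydroxide attack at a carbonyl shielded by two ortho substituents and deactivated by phenoxide formation may be slow, and prolonged heating may erode the silyl ether or cause air oxidation of the electron-rich ring.
Fallback, from 14 back to 15: the methyl group is removed by alkyl–oxygen cleavage instead, with LiI in refluxing pyridine under argon. This is an SN2 attack of iodide at the O-methyl carbon and is indifferent to the shielding of the carbonyl. Cold acidification returns 15, and any material that decarboxylates in the hot medium is already 16. This fallback makes no new compound (F0).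

3. Step 4. Partial equilibration of the oxaphosphetane (stereochemical drift) would erode the Z-selectivity and give a geometric isomer that is hard to remove from a long-chain ester.
Fallback, from 2 back to 10, with the alkene geometry set by syn-hydrogenation of an alkyne: 4-chlorobutylmagnesium bromide (from 1-bromo-4-chlorobutane and Mg) opens 2 under CuI catalysis to give (S)-8-chlorooctan-3-ol F4. TBSCl/imidazole gives (S)-tert-butyl[(8-chlorooctan-3-yl)oxy]dimethylsilane F5, and NaI in acetone gives (S)-tert-butyl[(8-iodooctan-3-yl)oxy]dimethylsilane F6. The dilithium dianion of dec-9-ynoic acid (n-BuLi 2 equiv, THF/DMPU) is alkylated at the acetylide carbon by F6 to give (S)-16-(tert-butyldimethylsilyloxy)octadec-9-ynoic acid F7. MeI/K2CO3 in DMF gives methyl (S)-16-(tert-butyldimethylsilyloxy)octadec-9-ynoate F8, and Lindlar semi-hydrogenation (H2, Pd/CaCO3–Pb, quinoline) returns the route at 10.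

**Further compounds**

F1 | step 5 | (9Z,16S)-16-(tert-butyldimethylsilyloxy)-N-methoxy-N-methyloctadec-9-enamide | CC[C@H](O[Si](C)(C)C(C)(C)C)CCCCC/C=C\CCCCCCCC(=O)N(C)OC
F2 | step 5 | 6-[(12Z,19S)-19-(tert-butyldimethylsilyloxy)-2,4-dioxohenicos-12-en-1-yl]-2,2-dimethyl-4H-1,3-dioxin-4-one | CC[C@H](O[Si](C)(C)C(C)(C)C)CCCCC/C=C\CCCCCCCC(=O)CC(=O)CC1=CC(=O)OC(C)(C)O1
F3 | step 5 | 7-hydroxy-2,2-dimethyl-5-[(8Z,15S)-15-(tert-butyldimethylsilyloxy)heptadec-8-en-1-yl]-4H-1,3-benzodioxin-4-one | CC[C@H](O[Si](C)(C)C(C)(C)C)CCCCC/C=C\CCCCCCCc1cc(O)cc2OC(C)(C)OC(=O)c12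
F0 | step 6 | none | none
F4 | step 4 | (S)-8-chlorooctan-3-ol | CC[C@H](O)CCCCCCl
F5 | step 4 | (S)-tert-butyl[(8-chlorooctan-3-yl)oxy]dimethylsilane | CC[C@H](O[Si](C)(C)C(C)(C)C)CCCCCCl
F6 | step 4 | (S)-tert-butyl[(8-iodooctan-3-yl)oxy]dimethylsilane | CC[C@H](O[Si](C)(C)C(C)(C)C)CCCCCI
F7 | step 4 | (S)-16-(tert-butyldimethylsilyloxy)octadec-9-ynoic acid | CC[C@H](O[Si](C)(C)C(C)(C)C)CCCCCC#CCCCCCCCC(=O)O
F8 | step 4 | methyl (S)-16-(tert-butyldimethylsilyloxy)octadec-9-ynoate | CC[C@H](O[Si](C)(C)C(C)(C)C)CCCCCC#CCCCCCCCC(=O)OC
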